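**Plan**
- Retrosynthesis: the five phenol groups are masked as benzyl ethers and a helper chlorine sits on C5 of ring A, all removed last. Before that, the dodecanoyl–aryl bond is cut to an aryl bromide and C4–H to a tertiary C4 carbinol.
- Strategic cut: the aryl ether bond O1–C8a and the bond C4–C4a are cut together. This removes ring A as a benzyne and leaves an acyclic aldol, (R)-ArCH(OH)–CH2–C(=O)–Ar'.
- Enabling feature: ring A carries O1 and C4 on adjacent carbons (C8a, C4a). In the chain O1–C2–C3–C4 the oxygen is a nucleophile and C4, at ketone level, an electrophile, which is the donor/acceptor pair an aryne takes up across its two carbons.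
- Forward order: ring B and the phloroglucinol ring are bought; chalcone, then asymmetric β-borylation/oxidation gives the aldol. Ring C (the pyran) is closed onto the incoming ring A in one step, followed by C4 reduction, acylation and deprotection.
- Stereochemistry: C2 (R) comes from the chiral copper catalyst in the conjugate borylation. C4 is set afterwards by hydride delivery to the C4 cation trans to the C2 aryl group, giving the 2,4-cis arrangement.

Key step: step 10

Remark: the SMILES is read as the (2R,4R) isomer, in which the two aryl groups on ring C are cis. Chroman numbering (O1, C2, C3, C4, C4a, C5 to C8, C8a) is used throughout. Intermediates carrying the C5 chlorine have the same spatial arrangement but the descriptor 4S, because chlorine raises the rank of C4a.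

**Route**

Step 1
Reactants: 1 1-(2,4,6-trihydroxyphenyl)ethan-1-one
Product: 2 1-[2,4,6-tris(benzyloxy)phenyl]ethan-1-one
Conditions: BnBr (3.6 equiv), K2CO3 (5 equiv), DMF, 70 °C
Reagents that add atoms: benzyl bromide, BrCc1ccccc1
Why: Williamson ether synthesis on all three phenoxides; excess halide and heat are used because the two ortho hydroxyls are hydrogen-bonded to the ketone.

Step 2
Reactants: 2 1-[2,4,6-tris(benzyloxy)phenyl]ethan-1-one
Product: 3 1-[2,4,6-tris(benzyloxy)-3-bromophenyl]ethan-1-one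
Conditions: NBS (1.0 equiv), MeCN, 0 °C, dark
Reagents that add atoms: N-bromosuccinimide, O=C1CCC(=O)N1Br
Why: electrophilic aromatic bromination at the one free ring position type, which is ortho/para to three alkoxy groups and should react far faster than the acetyl α-carbon in a polar solvent; the bromine is the placeholder for the dodecanoyl group.

Step 3
Reactants: 3 1-[2,4,6-tris(benzyloxy)-3-bromophenyl]ethan-1-one; 4 4-(benzyloxy)benzaldehyde
Product: 5 (E)-3-[4-(benzyloxy)phenyl]-1-[2,4,6-tris(benzyloxy)-3-bromophenyl]prop-2-en-1-one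
Conditions: KOH (aq), EtOH/THF, rt
Reagents that add atoms: none
Why: Claisen–Schmidt condensation (aldol addition then dehydration) of a methyl ketone with a non-enolisable aldehyde, giving the E enone under thermodynamic control.

Step 4
Reactants: 5 (E)-3-[4-(benzyloxy)phenyl]-1-[2,4,6-tris(benzyloxy)-3-bromophenyl]prop-2-en-1-one
Product: 6 (3R)-3-[4-(benzyloxy)phenyl]-1-[2,4,6-tris(benzyloxy)-3-bromophenyl]-3-(4,4,5,5-tetramethyl-1,3,2-dioxaborolan-2-yl)propan-1-one
Conditions: B2pin2 (1.1 equiv), CuCl (3 mol%), NaOtBu (3 mol%), (S)-1-[(R)-2-(diphenylphosphino)ferrocenyl]ethyldicyclohexylphosphine or its mirror image (3 mol%), MeOH (2 equiv), THF, rt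
Reagents that add atoms: bis(pinacolato)diboron, CC1(C)OB(OC1(C)C)B1OC(C)(C)C(C)(C)O1
Why: copper-catalysed enantioselective conjugate borylation, in which the ligated copper–boryl species adds to the β-carbon on the face fixed by the chiral bisphosphine and methanol protonates the copper enolate; the new C–B centre (future C2) is therefore catalyst-controlled, and the ligand antipode that gives the R boronate is to be fixed on the first run.

Step 5
Reactants: 6 (3R)-3-[4-(benzyloxy)phenyl]-1-[2,4,6-tris(benzyloxy)-3-bromophenyl]-3-(4,4,5,5-tetramethyl-1,3,2-dioxaborolan-2-yl)propan-1-one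
Product: 7 (3R)-3-[4-(benzyloxy)phenyl]-1-[2,4,6-tris(benzyloxy)-3-bromophenyl]-3-hydroxypropan-1-one
Conditions: NaBO3·4H2O (4 equiv), THF/H2O (1:1), rt
Reagents that add atoms: sodium perborate tetrahydrate, [Na+].[O-]OB=O.O.O.O.O
Why: oxidation of the secondary boronate by 1,2-shift of carbon from boron to oxygen goes with retention, so the R alcohol results (overall a formal asymmetric aldol), and the mild oxidant should spare the β-hydroxy ketone from dehydration.

Step 6
Reactants: 7 (3R)-3-[4-(benzyloxy)phenyl]-1-[2,4,6-tris(benzyloxy)-3-bromophenyl]-3-hydroxypropan-1-one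
Product: 8 (3R)-3-[4-(benzyloxy)phenyl]-1-[2,4,6-tris(benzyloxy)-3-bromophenyl]-3-[(trimethylsilyl)oxy]propan-1-one
Conditions: N-(trimethylsilyl)imidazole (1.3 equiv), CH2Cl2, 0 °C → rt
Reagents that add atoms: N-(trimethylsilyl)imidazole, C[Si](C)(C)n1ccnc1
Why: neutral O-silylation of a secondary alcohol, which stores the alkoxide in a form that fluoride can release later without any proton donor.

Step 7
Reactants: 9 4-(benzyloxy)phenol
Product: 10 4-(benzyloxy)-2-chlorophenol
Conditions: SO2Cl2 (1.0 equiv), CH2Cl2, 0 °C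
Reagents that add atoms: sulfuryl chloride, ClS(Cl)(=O)=O
Why: electrophilic chlorination of a para-blocked phenol, directed ortho to the free hydroxyl.

Step 8
Reactants: 10 4-(benzyloxy)-2-chlorophenol
Product: 11 4-(benzyloxy)-2-bromo-6-chlorophenol
Conditions: NBS (1.0 equiv), iPr2NH (10 mol%), CH2Cl2, 0 °C
Reagents that add atoms: N-bromosuccinimide, O=C1CCC(=O)N1Br
Why: amine-catalysed ortho-bromination of a phenol at the one remaining position ortho to the hydroxyl.

Step 9
Reactants: 11 4-(benzyloxy)-2-bromo-6-chlorophenol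
Product: 14 4-(benzyloxy)-2-chloro-6-(trimethylsilyl)phenyl trifluoromethanesulfonate, via aryl trimethylsilyl ether 12 (not isolated), via lithium 2-silylphenoxide 13 (not isolated)
Conditions: HMDS, THF, 65 °C, volatiles removed; n-BuLi (1.1 equiv), THF, −78 °C; Tf2O (1.2 equiv), −78 °C → rt
Reagents that add atoms: hexamethyldisilazane, C[Si](C)(C)N[Si](C)(C)C; trifluoromethanesulfonic anhydride, FC(F)(F)S(=O)(=O)OS(=O)(=O)C(F)(F)F
Why: standard entry to an ortho-silylaryl triflate by O-silylation, bromine–lithium exchange with anionic 1,3 O-to-C silyl shift (retro-Brook rearrangement) and O-triflation of the phenoxide; the chlorine is meta to the lithiated carbon and cannot be eliminated.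

Step 10
Reactants: 8 (3R)-3-[4-(benzyloxy)phenyl]-1-[2,4,6-tris(benzyloxy)-3-bromophenyl]-3-[(trimethylsilyl)oxy]propan-1-one; 14 4-(benzyloxy)-2-chloro-6-(trimethylsilyl)phenyl trifluoromethanesulfonate
Product: 17 (2R)-7-(benzyloxy)-2-[4-(benzyloxy)phenyl]-4-[2,4,6-tris(benzyloxy)-3-bromophenyl]-5-chlorochroman-4-ol (both C4 epimers), via cesium alkoxide 15 (not isolated), via aryne 16 (not isolated)
Conditions: 14 (1.6 equiv), CsF (3.5 equiv), 18-crown-6 (3.5 equiv), THF, −20 °C → rt; then H2O
Reagents that add atoms: none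
Why: Proposed new method: fluoride strips the trimethylsilyl groups from 8 and from 14, which gives the free alkoxide 15 and, by loss of triflate, the aryne 16 in a medium without proton donors; the alkoxide oxygen adds to the aryne carbon remote from chlorine and the aryl carbanion formed at the neighbouring carbon adds to the ketone carbon held in reach by the three-atom tether, so the O1–C8a and C4–C4a bonds arise in one cascade. The closest known reaction type is the fluoride-induced annulation of arynes with ortho-hydroxyaryl aldehydes and ketones, in which a phenoxide adds and the aryl carbanion is caught by the carbonyl group to give 9-hydroxyxanthenes; an aliphatic aldol alkoxide in this role is the extension proposed here. Ring C closes in the second event by 6-exo-trig attack of the carbanion at C4a on the C4 carbonyl group. C2 is not involved and keeps its R configuration, while the new carbinol centre C4 may form as either epimer, which does not matter because step 11 passes through the planar C4 cation. The step needs the oxygen to attack the future C8a and not C4a, which the chlorine on the carbon next to C4a should secure by polarising the aryne (attack remote from the halogen places the carbanion beside it); it also needs carbonyl capture to outrun protonation, chloride loss and retro-aldol cleavage of 15, for which the aprotic medium, the six-membered transition state, the low temperature and the excess of 14 (which can re-silylate free alkoxide while releasing more aryne) are provided.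

Step 11
Reactants: 17 (2R)-7-(benzyloxy)-2-[4-(benzyloxy)phenyl]-4-[2,4,6-tris(benzyloxy)-3-bromophenyl]-5-chlorochroman-4-ol
Product: 19 (2R,4S)-7-(benzyloxy)-2-[4-(benzyloxy)phenyl]-4-[2,4,6-tris(benzyloxy)-3-bromophenyl]-5-chlorochromane (2,4-cis), via benzylic cation 18 (not isolated)
Conditions: Et3SiH (5 equiv), CF3CO2H (3 equiv), CH2Cl2, −78 → −20 °C
Reagents that add atoms: none
Why: ionic hydrogenation, in which acid ionises the doubly benzylic tertiary alcohol to cation 18 (stabilised by O1 and the C7 benzyloxy group) and the silane delivers hydride along the pseudo-axial path of the half-chair that keeps the C2 aryl group pseudo-equatorial, that is trans to that aryl group, so the C4 aryl group should end up cis to it under control of C2.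

Step 12
Reactants: 20 dodecanoyl chloride; 21 N,O-dimethylhydroxylamine hydrochloride
Product: 22 N-methoxy-N-methyldodecanamide
Conditions: K2CO3 (aq), CH2Cl2, 0 °C → rt
Reagents that add atoms: none
Why: Schotten–Baumann acylation of the liberated amine by the acid chloride.

Step 13
Reactants: 19 (2R,4S)-7-(benzyloxy)-2-[4-(benzyloxy)phenyl]-4-[2,4,6-tris(benzyloxy)-3-bromophenyl]-5-chlorochromane; 22 N-methoxy-N-methyldodecanamide
Product: 24 1-{2,4,6-tris(benzyloxy)-3-[(2R,4S)-7-(benzyloxy)-2-[4-(benzyloxy)phenyl]-5-chlorochroman-4-yl]phenyl}dodecan-1-one, via aryllithium 23 (not isolated)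
Conditions: n-BuLi (1.05 equiv), THF, −78 °C; 22 (1.5 equiv), −78 → 0 °C; aq NH4Cl
Reagents that add atoms: none
Why: bromine–lithium exchange should be faster than attack on the C–Cl bond or benzylic deprotonation at −78 °C, and the aryllithium flanked by two alkoxy groups acylates the N-methoxy-N-methylamide through a chelated tetrahedral adduct that cannot add twice (Weinreb ketone synthesis).

Step 14
Reactants: 24 1-{2,4,6-tris(benzyloxy)-3-[(2R,4S)-7-(benzyloxy)-2-[4-(benzyloxy)phenyl]-5-chlorochroman-4-yl]phenyl}dodecan-1-one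
Product: 25 1-{2,4,6-trihydroxy-3-[(2R,4R)-7-hydroxy-2-(4-hydroxyphenyl)chroman-4-yl]phenyl}dodecan-1-one
Conditions: H2 (1 atm), 10% Pd/C, NaOAc (2 equiv), THF/MeOH (1:1), rt
Reagents that add atoms: none
Why: heterogeneous palladium-catalysed hydrogenolysis cleaves the five benzyl aryl ethers and, with acetate as acid scavenger, the C5–Cl bond (hydrodechlorination), while the flavan C2–O bond and the hydrogen-bonded acylphloroglucinol ketone should survive and neither stereocentre is touched (C4 becomes R by name only).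

**Compound list**

1 | 1-(2,4,6-trihydroxyphenyl)ethan-1-one | CC(=O)c1c(O)cc(O)cc1O | starting material
2 | 1-[2,4,6-tris(benzyloxy)phenyl]ethan-1-one | CC(=O)c1c(OCc2ccccc2)cc(OCc2ccccc2)cc1OCc1ccccc1 | intermediate
3 | 1-[2,4,6-tris(benzyloxy)-3-bromophenyl]ethan-1-one | CC(=O)c1c(OCc2ccccc2)c(Br)c(OCc2ccccc2)cc1OCc1ccccc1 | intermediate
4 | 4-(benzyloxy)benzaldehyde | O=Cc1ccc(OCc2ccccc2)cc1 | starting material
5 | (E)-3-[4-(benzyloxy)phenyl]-1-[2,4,6-tris(benzyloxy)-3-bromophenyl]prop-2-en-1-one | O=C(/C=C/c1ccc(OCc2ccccc2)cc1)c1c(OCc2ccccc2)c(Br)c(OCc2ccccc2)cc1OCc1ccccc1 | intermediate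
6 | (3R)-3-[4-(benzyloxy)phenyl]-1-[2,4,6-tris(benzyloxy)-3-bromophenyl]-3-(4,4,5,5-tetramethyl-1,3,2-dioxaborolan-2-yl)propan-1-one | O=C(C[C@H](c1ccc(OCc2ccccc2)cc1)B1OC(C)(C)C(C)(C)O1)c1c(OCc2ccccc2)c(Br)c(OCc2ccccc2)cc1OCc1ccccc1 | intermediate
7 | (3R)-3-[4-(benzyloxy)phenyl]-1-[2,4,6-tris(benzyloxy)-3-bromophenyl]-3-hydroxypropan-1-one | O=C(C[C@H](c1ccc(OCc2ccccc2)cc1)O)c1c(OCc2ccccc2)c(Br)c(OCc2ccccc2)cc1OCc1ccccc1 | intermediate
8 | (3R)-3-[4-(benzyloxy)phenyl]-1-[2,4,6-tris(benzyloxy)-3-bromophenyl]-3-[(trimethylsilyl)oxy]propan-1-one | O=C(C[C@H](c1ccc(OCc2ccccc2)cc1)O[Si](C)(C)C)c1c(OCc2ccccc2)c(Br)c(OCc2ccccc2)cc1OCc1ccccc1 | intermediate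
9 | 4-(benzyloxy)phenol | Oc1ccc(OCc2ccccc2)cc1 | starting material
10 | 4-(benzyloxy)-2-chlorophenol | Oc1ccc(OCc2ccccc2)cc1Cl | intermediate
11 | 4-(benzyloxy)-2-bromo-6-chlorophenol | Oc1c(Cl)cc(OCc2ccccc2)cc1Br | intermediate
12 | [4-(benzyloxy)-2-bromo-6-chlorophenoxy]trimethylsilane | C[Si](C)(C)Oc1c(Cl)cc(OCc2ccccc2)cc1Br | intermediate (not isolated)
13 | lithium 4-(benzyloxy)-2-chloro-6-(trimethylsilyl)phenolate | [Li+].[O-]c1c(Cl)cc(OCc2ccccc2)cc1[Si](C)(C)C | intermediate (not isolated)
14 | 4-(benzyloxy)-2-chloro-6-(trimethylsilyl)phenyl trifluoromethanesulfonate | C[Si](C)(C)c1cc(OCc2ccccc2)cc(Cl)c1OS(=O)(=O)C(F)(F)F | intermediate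
15 | cesium (1R)-1-[4-(benzyloxy)phenyl]-3-oxo-3-[2,4,6-tris(benzyloxy)-3-bromophenyl]propan-1-olate | O=C(C[C@H](c1ccc(OCc2ccccc2)cc1)[O-])c1c(OCc2ccccc2)c(Br)c(OCc2ccccc2)cc1OCc1ccccc1.[Cs+] | intermediate (not isolated)
16 | 5-(benzyloxy)-3-chlorobenzyne (5-(benzyloxy)-3-chloro-1,2-didehydrobenzene) | ClC1=CC(OCc2ccccc2)=CC#C1 | intermediate (not isolated)
17 | (2R)-7-(benzyloxy)-2-[4-(benzyloxy)phenyl]-4-[2,4,6-tris(benzyloxy)-3-bromophenyl]-5-chlorochroman-4-ol, both C4 epimers | OC1(c2c(OCc3ccccc3)c(Br)c(OCc3ccccc3)cc2OCc2ccccc2)C[C@H](c2ccc(OCc3ccccc3)cc2)Oc2cc(OCc3ccccc3)cc(Cl)c21 | intermediate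
18 | (2R)-7-(benzyloxy)-2-[4-(benzyloxy)phenyl]-4-[2,4,6-tris(benzyloxy)-3-bromophenyl]-5-chlorochroman-4-ylium trifluoroacetate | Brc1c(OCc2ccccc2)cc(OCc2ccccc2)c([C+]2C[C@H](c3ccc(OCc4ccccc4)cc3)Oc3cc(OCc4ccccc4)cc(Cl)c32)c1OCc1ccccc1.[O-]C(=O)C(F)(F)F | intermediate (not isolated)
19 | (2R,4S)-7-(benzyloxy)-2-[4-(benzyloxy)phenyl]-4-[2,4,6-tris(benzyloxy)-3-bromophenyl]-5-chlorochromane, 2,4-cis | Brc1c(OCc2ccccc2)cc(OCc2ccccc2)c([C@@H]2C[C@H](c3ccc(OCc4ccccc4)cc3)Oc3cc(OCc4ccccc4)cc(Cl)c32)c1OCc1ccccc1 | intermediate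
20 | dodecanoyl chloride | CCCCCCCCCCCC(=O)Cl | starting material
21 | N,O-dimethylhydroxylamine hydrochloride | CNOC.Cl | starting material
22 | N-methoxy-N-methyldodecanamide | CCCCCCCCCCCC(=O)N(C)OC | intermediate
23 | {2,4,6-tris(benzyloxy)-3-[(2R,4S)-7-(benzyloxy)-2-[4-(benzyloxy)phenyl]-5-chlorochroman-4-yl]phenyl}lithium | [Li]c1c(OCc2ccccc2)cc(OCc2ccccc2)c([C@@H]2C[C@H](c3ccc(OCc4ccccc4)cc3)Oc3cc(OCc4ccccc4)cc(Cl)c32)c1OCc1ccccc1 | intermediate (not isolated)
24 | 1-{2,4,6-tris(benzyloxy)-3-[(2R,4S)-7-(benzyloxy)-2-[4-(benzyloxy)phenyl]-5-chlorochroman-4-yl]phenyl}dodecan-1-one | CCCCCCCCCCCC(=O)c1c(OCc2ccccc2)cc(OCc2ccccc2)c([C@@H]2C[C@H](c3ccc(OCc4ccccc4)cc3)Oc3cc(OCc4ccccc4)cc(Cl)c32)c1OCc1ccccc1 | intermediate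
25 | 1-{2,4,6-trihydroxy-3-[(2R,4R)-7-hydroxy-2-(4-hydroxyphenyl)chroman-4-yl]phenyl}dodecan-1-one | CCCCCCCCCCCC(=O)c1c(O)cc(O)c([C@@H]2C[C@H](c3ccc(O)cc3)Oc3cc(O)ccc32)c1O | target

**Count and risks**

Total step count: 14. Longest linear sequence: 10 steps (steps 1, 2, 3, 4, 5, 6, 10, 11, 13, 14).

Steps most likely to fail:

1. Step 10 (Proposed new method). The unmasked alkoxide may undergo retro-aldol cleavage or β-elimination before it meets the aryne, with loss of material and of optical purity. The aryl carbanion may pick up a proton and stop at the open aryl ether, or expel chloride to give a second aryne. Oxygen attack at the wrong aryne carbon is also possible.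
   Fallback (known chemistry, sets out from 7, returns at 25): commercial 4-(benzyloxy)-1-bromo-2-fluorobenzene is lithiated with n-BuLi in THF at −78 °C, and 2.2 equiv of the 2-fluoroaryllithium are added to 7 at −78 °C. The first equivalent forms the lithium aldolate, which should not revert at this temperature. This gives (3R)-1-[4-(benzyloxy)-2-fluorophenyl]-3-[4-(benzyloxy)phenyl]-1-[2,4,6-tris(benzyloxy)-3-bromophenyl]propane-1,3-diol F1. KOtBu in DMF at 60–80 °C then closes ring C by intramolecular nucleophilic aromatic substitution of fluoride by the C3 alkoxide, giving (2R)-7-(benzyloxy)-2-[4-(benzyloxy)phenyl]-4-[2,4,6-tris(benzyloxy)-3-bromophenyl]chroman-4-ol F2. The positions of bromine and fluorine fix the regiochemistry, so no chlorine is needed. F2 is carried on by the chemistry of steps 11, 13 and 14: Et3SiH/CF3CO2H gives (2R,4R)-7-(benzyloxy)-2-[4-(benzyloxy)phenyl]-4-[2,4,6-tris(benzyloxy)-3-bromophenyl]chromane F3; n-BuLi then 22 gives 1-{2,4,6-tris(benzyloxy)-3-[(2R,4R)-7-(benzyloxy)-2-[4-(benzyloxy)phenyl]chroman-4-yl]phenyl}dodecan-1-one F4; hydrogenolysis over Pd/C gives 25.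

2. Step 11. Facial selectivity of hydride delivery may be poor, because the chlorine peri to C4 presses on the C4 aryl group and may favour the other half-chair. The cation may also lose a proton to the chromene, or open at C2–O1 with loss of C2 configuration.
   Fallback (sets out from 17, returns at 25): 17 is dehydrated under non-acidic conditions with methyl N-(triethylammoniosulfonyl)carbamate inner salt in THF at 50 °C to (2R)-7-(benzyloxy)-2-[4-(benzyloxy)phenyl]-4-[2,4,6-tris(benzyloxy)-3-bromophenyl]-5-chloro-2H-chromene F5. Bromine–lithium exchange and acylation with 22 as in step 13 give 1-{2,4,6-tris(benzyloxy)-3-[(2R)-7-(benzyloxy)-2-[4-(benzyloxy)phenyl]-5-chloro-2H-chromen-4-yl]phenyl}dodecan-1-one F6. Hydrogenation over Pd/C with NaOAc then adds hydrogen to the C3=C4 bond from the face opposite the C2 aryl group (syn addition on the catalyst surface, giving the cis product) and removes the benzyl groups and the chlorine in the same operation, giving 25.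

3. Step 14. Hydrogenolysis of the hindered, electron-rich C5–Cl bond may stall after the benzyl ethers have gone, leaving chlorinated polyphenol that is hard to separate.
   Fallback (sets out from 24, returns at 25): the chlorine is removed first at the protected stage by homogeneous transfer hydrodechlorination with Pd(OAc)2, tricyclohexylphosphine and HCO2Na in DMF at 90 °C (oxidative addition of zerovalent palladium into C–Cl, formate as hydride donor). This gives 1-{2,4,6-tris(benzyloxy)-3-[(2R,4R)-7-(benzyloxy)-2-[4-(benzyloxy)phenyl]chroman-4-yl]phenyl}dodecan-1-one F7, identical in structure with F4. Hydrogenolysis of the benzyl ethers alone (H2, Pd/C, THF/MeOH) then gives 25.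

**Further compounds**

F1 | step 10 | (3R)-1-[4-(benzyloxy)-2-fluorophenyl]-3-[4-(benzyloxy)phenyl]-1-[2,4,6-tris(benzyloxy)-3-bromophenyl]propane-1,3-diol, both C1 epimers | OC(C[C@H](c1ccc(OCc2ccccc2)cc1)O)(c1ccc(OCc2ccccc2)cc1F)c1c(OCc2ccccc2)c(Br)c(OCc2ccccc2)cc1OCc1ccccc1
F2 | step 10 | (2R)-7-(benzyloxy)-2-[4-(benzyloxy)phenyl]-4-[2,4,6-tris(benzyloxy)-3-bromophenyl]chroman-4-ol, both C4 epimers | OC1(c2c(OCc3ccccc3)c(Br)c(OCc3ccccc3)cc2OCc2ccccc2)C[C@H](c2ccc(OCc3ccccc3)cc2)Oc2cc(OCc3ccccc3)ccc21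
F3 | step 10 | (2R,4R)-7-(benzyloxy)-2-[4-(benzyloxy)phenyl]-4-[2,4,6-tris(benzyloxy)-3-bromophenyl]chromane | Brc1c(OCc2ccccc2)cc(OCc2ccccc2)c([C@@H]2C[C@H](c3ccc(OCc4ccccc4)cc3)Oc3cc(OCc4ccccc4)ccc32)c1OCc1ccccc1
F4 | step 10 | 1-{2,4,6-tris(benzyloxy)-3-[(2R,4R)-7-(benzyloxy)-2-[4-(benzyloxy)phenyl]chroman-4-yl]phenyl}dodecan-1-one | CCCCCCCCCCCC(=O)c1c(OCc2ccccc2)cc(OCc2ccccc2)c([C@@H]2C[C@H](c3ccc(OCc4ccccc4)cc3)Oc3cc(OCc4ccccc4)ccc32)c1OCc1ccccc1
F5 | step 11 | (2R)-7-(benzyloxy)-2-[4-(benzyloxy)phenyl]-4-[2,4,6-tris(benzyloxy)-3-bromophenyl]-5-chloro-2H-chromene | Brc1c(OCc2ccccc2)cc(OCc2ccccc2)c(C2=C[C@H](c3ccc(OCc4ccccc4)cc3)Oc3cc(OCc4ccccc4)cc(Cl)c32)c1OCc1ccccc1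
F6 | step 11 | 1-{2,4,6-tris(benzyloxy)-3-[(2R)-7-(benzyloxy)-2-[4-(benzyloxy)phenyl]-5-chloro-2H-chromen-4-yl]phenyl}dodecan-1-one | CCCCCCCCCCCC(=O)c1c(OCc2ccccc2)cc(OCc2ccccc2)c(C2=C[C@H](c3ccc(OCc4ccccc4)cc3)Oc3cc(OCc4ccccc4)cc(Cl)c32)c1OCc1ccccc1
F7 | step 14 | 1-{2,4,6-tris(benzyloxy)-3-[(2R,4R)-7-(benzyloxy)-2-[4-(benzyloxy)phenyl]chroman-4-yl]phenyl}dodecan-1-one | CCCCCCCCCCCC(=O)c1c(OCc2ccccc2)cc(OCc2ccccc2)c([C@@H]2C[C@H](c3ccc(OCc4ccccc4)cc3)Oc3cc(OCc4ccccc4)ccc32)c1OCc1ccccc1
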